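## Retrosynthetic overview

- The target is released by one mild base-mediated removal of six aryl acetates and one aldehyde gem-diacetate from the fully assembled ketone.
- Key disconnection: the aroyl C(=O)–aryl bond. The cyclohexene carbaldehyde is used as an acyl-anion equivalent (acyl radical, then acyl–nickel) against the electrophilic C–Br carbon of 4-bromoresorcinol diacetate, so two natively electrophilic carbons are joined.
- The aldehyde comes from an exo-selective, enantioselective iminium-catalysed Diels–Alder reaction of an (E)-aryl diene with (E)-2,4-diacetoxycinnamaldehyde. This forms the only new ring (the cyclohexene) and all three stereocentres.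
- The diene comes from a Heck reaction of protected 5-bromo-2,4-dihydroxybenzaldehyde with isoprene, and the enal from a Wittig reaction on protected 2,4-dihydroxybenzaldehyde. The three arenes are bought.

Assumption: ring locants in the "Why" lines are those of aldehyde 13 (C1 bears the carbonyl carbon, C2 the formyl-arene, C6 the resorcinol ring, C3=C4 is the alkene); catalyst-bound iminium ions and the transient acyl radical are numbered as non-isolated compounds.

## Route

Step 1
Reactants: 1 5-bromo-2,4-dihydroxybenzaldehyde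
Product: 2 [2,4-bis(acetyloxy)-5-bromophenyl]methanediyl diacetate
Conditions: Ac2O (excess), cat. H2SO4, 0 °C → rt
Reagents that add atoms: acetic anhydride CC(=O)OC(C)=O
Why: Acid-catalysed acetylation caps both phenols and converts the aldehyde into its gem-diacetate (acylal), which masks the aromatic aldehyde C–H so that it cannot compete in steps 6 and 7; no stereocentre.

Step 2
Reactants: 2 [2,4-bis(acetyloxy)-5-bromophenyl]methanediyl diacetate; 3 isoprene
Product: 4 {2,4-bis(acetyloxy)-5-[(1E)-3-methylbuta-1,3-dien-1-yl]phenyl}methanediyl diacetate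
Conditions: Pd(OAc)2 (5 mol%), P(o-tol)3 (10 mol%), Et3N, isoprene (5 equiv), MeCN, 100 °C, sealed tube
Reagents that add atoms: none
Why: Mizoroki–Heck reaction, in which aryl–Pd adds to the unsubstituted vinyl terminus of isoprene and syn β-hydride elimination gives the conjugated (E)-1-aryl-3-methylbuta-1,3-diene; aryl acetates and the acylal tolerate the non-nucleophilic base.

Step 3
Reactants: 5 2,4-dihydroxybenzaldehyde
Product: 6 4-formyl-1,3-phenylene diacetate
Conditions: Ac2O, pyridine, cat. DMAP, CH2Cl2, 0 °C → rt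
Reagents that add atoms: acetic anhydride CC(=O)OC(C)=O
Why: Base-mediated O-acetylation (nucleophilic catalysis) caps both phenols while the aldehyde stays free because no acid is present.

Step 4
Reactants: 6 4-formyl-1,3-phenylene diacetate; 7 (triphenylphosphoranylidene)acetaldehyde
Product: 8 4-[(1E)-3-oxoprop-1-en-1-yl]-1,3-phenylene diacetate
Conditions: 7 (1.05 equiv), toluene, 80 °C
Reagents that add atoms: none
Why: Wittig olefination with a stabilised ylide gives the two-carbon-homologated (E)-enal; the acetoxy groups make the aldehyde electrophilic enough, and a slight excess of ylide limits over-homologation.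

Step 5
Reactants: 9 4-bromoresorcinol
Product: 10 4-bromo-1,3-phenylene diacetate
Conditions: Ac2O, pyridine, cat. DMAP, CH2Cl2, 0 °C → rt
Reagents that add atoms: acetic anhydride CC(=O)OC(C)=O
Why: O-Acetylation gives the aryl bromide partner in the same protecting-group format as the other fragments.

Step 6
Reactants: 4 {2,4-bis(acetyloxy)-5-[(1E)-3-methylbuta-1,3-dien-1-yl]phenyl}methanediyl diacetate; 8 4-[(1E)-3-oxoprop-1-en-1-yl]-1,3-phenylene diacetate
Product: 13 (1R,2R,6S)-2-[2,4-bis(acetyloxy)-5-(diacetoxymethyl)phenyl]-6-[2,4-bis(acetyloxy)phenyl]-4-methylcyclohex-3-ene-1-carbaldehyde, via dienophile iminium trifluoroacetate 11 (not isolated), via cycloadduct iminium trifluoroacetate 12 (not isolated)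
Conditions: (S)-2-{bis[3,5-bis(trifluoromethyl)phenyl](triethylsilyloxy)methyl}pyrrolidine (20 mol%), CF3CO2H (20 mol%), 4 (1.5 equiv), toluene, 4 °C → rt
Reagents that add atoms: none
Why: Iminium-ion (LUMO-lowering) organocatalytic Diels–Alder reaction, in which the diene CH2 terminus bonds to the enal β-carbon ("ortho/para" regiochemistry), the (E)-enal fixes C1/C6 trans, the silyloxydiarylmethyl group of the (S)-catalyst blocks the Re face of the β-carbon so the diene adds to the Si face (6S, 1R), and the exo approach away from the bulky iminium, as in exo-selective diarylprolinol silyl ether Diels–Alder reactions of cinnamaldehydes, places the C2 aryl trans to the formyl group (2R), giving the all-trans adduct after hydrolysis of 12.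

Step 7
Reactants: 13 (1R,2R,6S)-2-[2,4-bis(acetyloxy)-5-(diacetoxymethyl)phenyl]-6-[2,4-bis(acetyloxy)phenyl]-4-methylcyclohex-3-ene-1-carbaldehyde; 10 4-bromo-1,3-phenylene diacetate
Product: 15 {(1R,2R,6S)-2-[2,4-bis(acetyloxy)-5-(diacetoxymethyl)phenyl]-6-[2,4-bis(acetyloxy)phenyl]-4-methylcyclohex-3-en-1-yl}[2,4-bis(acetyloxy)phenyl]methanone, via acyl radical 14 (not isolated)
Conditions: [Ir{dF(CF3)ppy}2(dtbbpy)]PF6 (1 mol%), NiBr2·dtbbpy (10 mol%), quinuclidine (10 mol%), K2CO3 (1.5 equiv), 10 (2 equiv), 1,4-dioxane, blue LEDs, rt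
Reagents that add atoms: none
Why: Nickel/photoredox/hydrogen-atom-transfer aldehyde C–H arylation, in which the quinuclidinium radical cation abstracts the hydridic formyl hydrogen (the acylal C–H is electron-poor and hindered), the nucleophilic acyl radical 14 is captured by the aryl–nickel species from 10 and reductive elimination gives the ketone, so the aldehyde carbon acts as an acyl-anion equivalent toward the C–Br carbon; no stereocentre is formed and the α-centre C1 is untouched and already in its thermodynamic trans,trans arrangement.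

Step 8
Reactants: 15 {(1R,2R,6S)-2-[2,4-bis(acetyloxy)-5-(diacetoxymethyl)phenyl]-6-[2,4-bis(acetyloxy)phenyl]-4-methylcyclohex-3-en-1-yl}[2,4-bis(acetyloxy)phenyl]methanone
Product: 16 5-[(1R,5S,6R)-6-(2,4-dihydroxybenzoyl)-5-(2,4-dihydroxyphenyl)-3-methylcyclohex-2-en-1-yl]-2,4-dihydroxybenzaldehyde
Conditions: K2CO3 (2 equiv), degassed MeOH, 0 °C → rt; then pH 6 phosphate buffer
Reagents that add atoms: none
Why: Base-mediated transesterification (Zemplén-type methanolysis) removes the six aryl acetates and collapses the acylal to the aldehyde, the only epimerisable centre (α to the ketone) is already all-equatorial so base cannot scramble it, and the near-neutral work-up avoids acid-catalysed chroman formation from the ortho-phenol and the ring alkene.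

## Compound list

1 | 5-bromo-2,4-dihydroxybenzaldehyde | O=Cc1cc(Br)c(O)cc1O | starting material
2 | [2,4-bis(acetyloxy)-5-bromophenyl]methanediyl diacetate | CC(=O)OC(OC(C)=O)c1cc(Br)c(OC(C)=O)cc1OC(C)=O | intermediate
3 | isoprene (2-methylbuta-1,3-diene) | C=CC(C)=C | starting material
4 | {2,4-bis(acetyloxy)-5-[(1E)-3-methylbuta-1,3-dien-1-yl]phenyl}methanediyl diacetate | C=C(C)/C=C/c1cc(C(OC(C)=O)OC(C)=O)c(OC(C)=O)cc1OC(C)=O | intermediate
5 | 2,4-dihydroxybenzaldehyde | O=Cc1ccc(O)cc1O | starting material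
6 | 4-formyl-1,3-phenylene diacetate (2,4-diacetoxybenzaldehyde) | CC(=O)Oc1ccc(C=O)c(OC(C)=O)c1 | intermediate
7 | (triphenylphosphoranylidene)acetaldehyde | O=CC=P(c1ccccc1)(c1ccccc1)c1ccccc1 | starting material
8 | 4-[(1E)-3-oxoprop-1-en-1-yl]-1,3-phenylene diacetate ((E)-2,4-diacetoxycinnamaldehyde) | CC(=O)Oc1ccc(/C=C/C=O)c(OC(C)=O)c1 | intermediate
9 | 4-bromoresorcinol (4-bromobenzene-1,3-diol) | Oc1ccc(Br)c(O)c1 | starting material
10 | 4-bromo-1,3-phenylene diacetate | CC(=O)Oc1ccc(Br)c(OC(C)=O)c1 | intermediate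
11 | dienophile iminium trifluoroacetate (enal 8 condensed with the (S)-diarylprolinol silyl ether catalyst) | CC(=O)Oc1ccc(/C=C/C=[N+]2CCC[C@H]2C(O[Si](CC)(CC)CC)(c2cc(C(F)(F)F)cc(C(F)(F)F)c2)c2cc(C(F)(F)F)cc(C(F)(F)F)c2)c(OC(C)=O)c1.[O-]C(=O)C(F)(F)F | intermediate
12 | cycloadduct iminium trifluoroacetate (iminium of 13 with the catalyst) | CC1=C[C@@H](c2cc(C(OC(C)=O)OC(C)=O)c(OC(C)=O)cc2OC(C)=O)[C@H](C=[N+]2CCC[C@H]2C(O[Si](CC)(CC)CC)(c2cc(C(F)(F)F)cc(C(F)(F)F)c2)c2cc(C(F)(F)F)cc(C(F)(F)F)c2)[C@@H](c2ccc(OC(C)=O)cc2OC(C)=O)C1.[O-]C(=O)C(F)(F)F | intermediate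
13 | (1R,2R,6S)-2-[2,4-bis(acetyloxy)-5-(diacetoxymethyl)phenyl]-6-[2,4-bis(acetyloxy)phenyl]-4-methylcyclohex-3-ene-1-carbaldehyde (all-trans) | CC1=C[C@@H](c2cc(C(OC(C)=O)OC(C)=O)c(OC(C)=O)cc2OC(C)=O)[C@H](C=O)[C@@H](c2ccc(OC(C)=O)cc2OC(C)=O)C1 | intermediate
14 | acyl radical of 13 (formyl hydrogen removed) | CC1=C[C@@H](c2cc(C(OC(C)=O)OC(C)=O)c(OC(C)=O)cc2OC(C)=O)[C@H]([C]=O)[C@@H](c2ccc(OC(C)=O)cc2OC(C)=O)C1 | intermediate
15 | {(1R,2R,6S)-2-[2,4-bis(acetyloxy)-5-(diacetoxymethyl)phenyl]-6-[2,4-bis(acetyloxy)phenyl]-4-methylcyclohex-3-en-1-yl}[2,4-bis(acetyloxy)phenyl]methanone | CC1=C[C@@H](c2cc(C(OC(C)=O)OC(C)=O)c(OC(C)=O)cc2OC(C)=O)[C@H](C(=O)c2ccc(OC(C)=O)cc2OC(C)=O)[C@@H](c2ccc(OC(C)=O)cc2OC(C)=O)C1 | intermediate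
16 | 5-[(1R,5S,6R)-6-(2,4-dihydroxybenzoyl)-5-(2,4-dihydroxyphenyl)-3-methylcyclohex-2-en-1-yl]-2,4-dihydroxybenzaldehyde | CC1=C[C@@H](c2cc(C=O)c(O)cc2O)[C@H](C(=O)c2ccc(O)cc2O)[C@@H](c2ccc(O)cc2O)C1 | target

## Step count and risks

Total step count: 8. Longest linear sequence: 5 (steps 1, 2, 6, 7, 8).

The three steps most likely to fail:

1. Step 6 (Diels–Alder). A β-aryl enal and an acyclic 1-aryl diene are sluggish under iminium catalysis, and the exo preference is carried over from cyclopentadiene cases, not shown for this diene class. Fallback: set out from 4 and 8 and run the cycloaddition without catalyst under high pressure (10–12 kbar, CH2Cl2, rt). This gives the racemic all-trans aldehyde F1 after silica separation from the endo isomer. The enantiomers are then separated by preparative chromatography on a chiral stationary phase, and the route is rejoined at 13.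

2. Step 7 (acyl C–H arylation). The aldehyde is α-branched and flanked by two aryl-bearing carbons, the bromide is ortho-substituted, and decarbonylation of 14 or hydrogen abstraction at other C–H bonds could compete. Fallback: set out from 13 and oxidise it (NaClO2, NaH2PO4, 2-methyl-2-butene, t-BuOH/H2O) to the carboxylic acid F2. Convert this with 2,2′-dipyridyl disulfide and PPh3 into the S-(pyridin-2-yl) thioester F3. Couple F3 with bromide 10 by nickel-catalysed reductive cross-electrophile coupling (NiBr2·dme, dtbbpy, Zn, DMA, rt), which returns to the route at 15.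

3. Step 2 (Heck reaction with isoprene). Arylation at the isopropenyl terminus and thermal dimerisation of the diene can erode the yield. Fallback: set out from 2 and run the Heck reaction with 2-methylbut-3-en-2-ol (Pd(OAc)2, P(o-tol)3, Et3N, MeCN, 90 °C) to the tertiary allylic alcohol F4. Dehydrate it with MsCl and Et3N in CH2Cl2 (0 °C → rt), which returns to the route at 4.

Further compounds

F1 | step 6 | racemic all-trans 2-[2,4-bis(acetyloxy)-5-(diacetoxymethyl)phenyl]-6-[2,4-bis(acetyloxy)phenyl]-4-methylcyclohex-3-ene-1-carbaldehyde (13 and its enantiomer, 1:1) | CC1=C[C@@H](c2cc(C(OC(C)=O)OC(C)=O)c(OC(C)=O)cc2OC(C)=O)[C@H](C=O)[C@@H](c2ccc(OC(C)=O)cc2OC(C)=O)C1.CC1=C[C@H](c2cc(C(OC(C)=O)OC(C)=O)c(OC(C)=O)cc2OC(C)=O)[C@@H](C=O)[C@H](c2ccc(OC(C)=O)cc2OC(C)=O)C1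
F2 | step 7 | (1R,2R,6S)-2-[2,4-bis(acetyloxy)-5-(diacetoxymethyl)phenyl]-6-[2,4-bis(acetyloxy)phenyl]-4-methylcyclohex-3-ene-1-carboxylic acid | CC1=C[C@@H](c2cc(C(OC(C)=O)OC(C)=O)c(OC(C)=O)cc2OC(C)=O)[C@H](C(=O)O)[C@@H](c2ccc(OC(C)=O)cc2OC(C)=O)C1
F3 | step 7 | S-(pyridin-2-yl) (1R,2R,6S)-2-[2,4-bis(acetyloxy)-5-(diacetoxymethyl)phenyl]-6-[2,4-bis(acetyloxy)phenyl]-4-methylcyclohex-3-ene-1-carbothioate | CC1=C[C@@H](c2cc(C(OC(C)=O)OC(C)=O)c(OC(C)=O)cc2OC(C)=O)[C@H](C(=O)Sc2ccccn2)[C@@H](c2ccc(OC(C)=O)cc2OC(C)=O)C1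
F4 | step 2 | {2,4-bis(acetyloxy)-5-[(1E)-3-hydroxy-3-methylbut-1-en-1-yl]phenyl}methanediyl diacetate | CC(C)(O)/C=C/c1cc(C(OC(C)=O)OC(C)=O)c(OC(C)=O)cc1OC(C)=O
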